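## Retrosynthetic overview

1. Aikupikoxide D ⇒ oxidation of an allylic alcohol ⇒ C9–C10 disconnection: a C9 aldehyde on the finished 1,2-dioxane plus a 2-lithioalkene made by Shapiro reaction from 6-hydroxy-6-methylheptan-2-one (from 6-methylhept-5-en-2-one).
2. C9 aldehyde ⇒ ozonolysis of a second (E)-2-methyl-2-enoate arm on a dioxane diester.
3. Key disconnection (the only ring): the C3–O bond, by 6-exo conjugate addition of a C6 tertiary hydroperoxide to the enoate. It is run as a catalytic desymmetrisation of an achiral hydroperoxide with two identical enoate arms, so C6, C3 and C2 are all set in the ring-forming step.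
4. Achiral hydroperoxide ⇒ tertiary alcohol (H2O2/H+) ⇒ two-directional ozonolysis/Wittig of 5-methylnona-1,8-dien-5-ol ⇒ ethyl acetate + two but-3-enyl Grignard units.
5. Ring order: the 1,2-dioxane is the single ring and is closed in step 4; all later steps are side-chain work under peroxide-safe conditions.

Assumption: the presumed biosynthesis is taken as hydroperoxidation at C6 of an acyclic polyene ester followed by 6-exo conjugate addition of that hydroperoxide to the (2E)-2-methyl-2-enoate, with the enone arising by later allylic oxidation; chain numbering runs from C1 (ester carbon) to C14 (carbinol carbon), and the target read from the SMILES is 2S,3S,6R.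

Note on labels: the CIP label at C6 is S in 9 and 17 and R in 10, 11 and 18. Only the priority of the side-chain arm changes; the spatial arrangement is the same throughout.

## Route

Step 1
Reactants: 1 ethyl acetate; 2 but-3-en-1-ylmagnesium bromide (2.3 equiv)
Product: 3 5-methylnona-1,8-dien-5-ol
Conditions: THF, 0 °C to rt; then 1 M aq. HCl, 0 °C
Reagents that add atoms: none
Why: Double Grignard addition to an ester (via the methyl ketone) gives the tertiary carbinol with two identical arms, so no stereocentre is formed.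

Step 2
Reactants: 3 5-methylnona-1,8-dien-5-ol; 4 methyl 2-(triphenyl-λ5-phosphanylidene)propanoate (5 equiv)
Product: 7 dimethyl (2E,9E)-6-hydroxy-2,6,10-trimethylundeca-2,9-dienedioate, via bis-ozonide 5 (not isolated), via 4-hydroxy-4-methylheptanedial 6 (not isolated)
Conditions: O3, CH2Cl2, −78 °C; PPh3 (2.2 equiv), −78 °C to rt; then 4, toluene, 80 °C
Reagents that add atoms: ozone, [O-][O+]=O (its oxygen atoms are present in 5 and 6 only; none remains in 7)
Why: Ozonolysis with reductive work-up gives the dialdehyde (held largely as its lactol), which reacts through the open form in a double Wittig olefination; the stabilised α-methyl ylide gives the (E)-trisubstituted enoates and its excess consumes the formaldehyde set free.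

Step 3
Reactants: 7 dimethyl (2E,9E)-6-hydroxy-2,6,10-trimethylundeca-2,9-dienedioate
Product: 8 dimethyl (2E,9E)-6-hydroperoxy-2,6,10-trimethylundeca-2,9-dienedioate (achiral)
Conditions: 50% aq. H2O2 (20 equiv), H2SO4 (0.2 equiv), THF, 0 °C to rt
Reagents that add atoms: hydrogen peroxide, OO
Why: Acid-catalysed SN1 perhydrolysis of a tertiary alcohol, in which the tertiary cation is trapped by the large excess of H2O2 while the electron-poor enoate double bonds do not compete; C6 stays achiral because both arms are identical.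

Step 4
Reactants: 8 dimethyl (2E,9E)-6-hydroperoxy-2,6,10-trimethylundeca-2,9-dienedioate
Product: 9 methyl (2S)-2-[(3S,6S)-6-[(3E)-5-methoxy-4-methyl-5-oxopent-3-en-1-yl]-6-methyl-1,2-dioxan-3-yl]propanoate
Conditions: 1-[3,5-bis(trifluoromethyl)phenyl]-3-[(2S)-3,3-dimethyl-1-{[tris(4-methoxyphenyl)-λ5-phosphanylidene]amino}butan-2-yl]thiourea (10 mol%), toluene (0.02 M), −20 °C
Reagents that add atoms: none
Why: Proposed new method: catalytic desymmetrising 6-exo-trig peroxy-Michael addition, in which the iminophosphorane deprotonates the hydroperoxide, the thiourea hydrogen-bonds one enoate carbonyl and the peroxide oxygen adds through a chair transition state to the Si face of C3 of the pro-S arm (this sets 3S and, through the choice of arm with the free arm axial and the methyl equatorial, the C6 centre in the 3,6-cis sense), after which the P–N–H proton held at the new C–O oxygen is passed within the contact ion pair to the same face of the enolate (net syn addition across the (E)-enoate, setting 2S against the weak anti preference of free β-alkoxy enolates); the closest known reaction types are the amine-mediated cyclisation of hydroperoxy enoates to 1,2-dioxanes (stereoisomer mixtures) and iminophosphorane-catalysed enantioselective oxa- and sulfa-Michael additions to unactivated α,β-unsaturated esters.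

Step 5
Reactants: 9 methyl (2S)-2-[(3S,6S)-6-[(3E)-5-methoxy-4-methyl-5-oxopent-3-en-1-yl]-6-methyl-1,2-dioxan-3-yl]propanoate
Product: 11 methyl (2S)-2-[(3S,6R)-6-methyl-6-(3-oxopropyl)-1,2-dioxan-3-yl]propanoate, via trioxolane ozonide 10 (not isolated)
Conditions: O3, CH2Cl2, −78 °C; then Me2S (5 equiv), −78 °C to rt
Reagents that add atoms: ozone, [O-][O+]=O
Why: Ozonolysis (Criegee mechanism) cleaves the only C=C, and Me2S reduces the ozonide without touching the dialkyl peroxide, which like the saturated ester is inert to ozone at −78 °C, so no stereocentre is affected.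

Step 6
Reactants: 12 6-methylhept-5-en-2-one
Product: 13 6-hydroxy-6-methylheptan-2-one
Conditions: 35% aq. H2SO4, 0 °C to rt
Reagents that add atoms: water, O
Why: Markovnikov acid-catalysed hydration of the trisubstituted alkene via the tertiary cation; no stereocentre is formed.

Step 7
Reactants: 13 6-hydroxy-6-methylheptan-2-one; 14 2,4,6-tri(propan-2-yl)benzenesulfonohydrazide
Product: 15 N'-(6-hydroxy-6-methylheptan-2-ylidene)-2,4,6-tri(propan-2-yl)benzenesulfonohydrazide
Conditions: MeOH, HCl (cat.), rt
Reagents that add atoms: none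
Why: Acid-catalysed condensation of the ketone with the sulfonyl hydrazide gives the hydrazone needed for the Shapiro reaction and leaves the tertiary alcohol untouched.

Step 8
Reactants: 15 N'-(6-hydroxy-6-methylheptan-2-ylidene)-2,4,6-tri(propan-2-yl)benzenesulfonohydrazide (1.1 equiv); 11 methyl (2S)-2-[(3S,6R)-6-methyl-6-(3-oxopropyl)-1,2-dioxan-3-yl]propanoate
Product: 17 methyl (2S)-2-[(3S,6S)-6-[(3RS)-3,8-dihydroxy-8-methyl-4-methylidenenonyl]-6-methyl-1,2-dioxan-3-yl]propanoate (about 1:1 at the new carbinol carbon), via lithium 6-lithio-2-methylhept-6-en-2-olate 16 (not isolated)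
Conditions: n-BuLi (3.0 equiv to 15), THF, −78 °C to 0 °C; cooled to −78 °C and added to 11 in THF, −78 °C, 20 min; AcOH, −78 °C
Reagents that add atoms: none
Why: Shapiro reaction, in which the third equivalent of n-BuLi removes a methyl proton and loss of sulfinate and N2 gives the 2-lithioalkene, whose 1,2-addition to the aldehyde at −78 °C is far faster than attack on the hindered ester or the O–O bond; the new carbinol centre forms without control and is removed in step 9.

Step 9
Reactants: 17 methyl (2S)-2-[(3S,6S)-6-[(3RS)-3,8-dihydroxy-8-methyl-4-methylidenenonyl]-6-methyl-1,2-dioxan-3-yl]propanoate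
Product: 18 aikupikoxide D, methyl (2S)-2-[(3S,6R)-6-(8-hydroxy-8-methyl-4-methylidene-3-oxononyl)-6-methyl-1,2-dioxan-3-yl]propanoate
Conditions: Dess–Martin periodinane (1.3 equiv), CH2Cl2, 0 °C to rt
Reagents that add atoms: none
Why: Dess–Martin oxidation converts the secondary allylic alcohol into the enone under near-neutral conditions that leave the tertiary alcohol, the ester and the peroxide untouched, and it erases the stereorandom carbinol centre.

## Compound list

1 | ethyl acetate | CCOC(C)=O | starting material
2 | but-3-en-1-ylmagnesium bromide | C=CCC[Mg]Br | starting material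
3 | 5-methylnona-1,8-dien-5-ol | C=CCCC(C)(O)CCC=C | intermediate
4 | methyl 2-(triphenyl-λ5-phosphanylidene)propanoate | COC(=O)C(C)=P(c1ccccc1)(c1ccccc1)c1ccccc1 | starting material
5 | 3-methyl-1,5-bis(1,2,4-trioxolan-3-yl)pentan-3-ol (bis-ozonide, stereoisomer mixture, not isolated) | CC(O)(CCC1OCOO1)CCC1OCOO1 | intermediate
6 | 4-hydroxy-4-methylheptanedial (in equilibrium with its five-membered lactol, not isolated) | CC(O)(CCC=O)CCC=O | intermediate
7 | dimethyl (2E,9E)-6-hydroxy-2,6,10-trimethylundeca-2,9-dienedioate | COC(=O)/C(C)=C/CCC(C)(O)CC/C=C(\C)C(=O)OC | intermediate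
8 | dimethyl (2E,9E)-6-hydroperoxy-2,6,10-trimethylundeca-2,9-dienedioate | COC(=O)/C(C)=C/CCC(C)(OO)CC/C=C(\C)C(=O)OC | intermediate
9 | methyl (2S)-2-[(3S,6S)-6-[(3E)-5-methoxy-4-methyl-5-oxopent-3-en-1-yl]-6-methyl-1,2-dioxan-3-yl]propanoate | COC(=O)/C(C)=C/CC[C@@]1(C)CC[C@@H]([C@H](C)C(=O)OC)OO1 | intermediate
10 | methyl 5-{2-[(3R,6S)-6-[(2S)-1-methoxy-1-oxopropan-2-yl]-3-methyl-1,2-dioxan-3-yl]ethyl}-3-methyl-1,2,4-trioxolane-3-carboxylate (ozonide of 9, trioxolane centres unspecified, not isolated) | COC(=O)C1(C)OC(CC[C@@]2(C)CC[C@@H]([C@H](C)C(=O)OC)OO2)OO1 | intermediate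
11 | methyl (2S)-2-[(3S,6R)-6-methyl-6-(3-oxopropyl)-1,2-dioxan-3-yl]propanoate | O=CCC[C@@]1(C)CC[C@@H]([C@H](C)C(=O)OC)OO1 | intermediate
12 | 6-methylhept-5-en-2-one | CC(=O)CCC=C(C)C | starting material
13 | 6-hydroxy-6-methylheptan-2-one | CC(=O)CCCC(C)(C)O | intermediate
14 | 2,4,6-tri(propan-2-yl)benzenesulfonohydrazide | CC(C)c1cc(C(C)C)c(S(=O)(=O)NN)c(C(C)C)c1 | starting material
15 | N'-(6-hydroxy-6-methylheptan-2-ylidene)-2,4,6-tri(propan-2-yl)benzenesulfonohydrazide | CC(CCCC(C)(C)O)=NNS(=O)(=O)c1c(C(C)C)cc(C(C)C)cc1C(C)C | intermediate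
16 | lithium 6-lithio-2-methylhept-6-en-2-olate (not isolated) | [Li]C(=C)CCCC(C)(C)O[Li] | intermediate
17 | methyl (2S)-2-[(3S,6S)-6-[(3RS)-3,8-dihydroxy-8-methyl-4-methylidenenonyl]-6-methyl-1,2-dioxan-3-yl]propanoate | C=C(CCCC(C)(C)O)C(O)CC[C@@]1(C)CC[C@@H]([C@H](C)C(=O)OC)OO1 | intermediate
18 | aikupikoxide D, methyl (2S)-2-[(3S,6R)-6-(8-hydroxy-8-methyl-4-methylidene-3-oxononyl)-6-methyl-1,2-dioxan-3-yl]propanoate | C=C(CCCC(C)(C)O)C(=O)CC[C@@]1(C)CC[C@@H]([C@H](C)C(=O)OC)OO1 | target

## Step count and risks

Total: 9 steps (steps 6 and 7 make the side-chain fragment). Longest linear sequence: 7 steps (1, 2, 3, 4, 5, 8, 9).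

**Most likely to fail, first: step 4.** One catalyst has to control the face at C3, the choice of arm (C6) and the protonation at C2.
- The 3,6-cis/trans choice has almost no intrinsic bias, because methyl and a primary alkyl arm are of similar size.
- Free β-alkoxy enolates tend to protonate anti to the oxygen, which would give the 2R epimer.
- The peroxy enolate can close to an epoxy alcohol.
- The addition is reversible.
- Which antipode of the catalyst gives 3S must be found in a first screen; both are available from L- or D-tert-leucine.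
- The diastereomers of 9 are separable, and every unwanted isomer can be returned to achiral 8 by base-induced retro-Michael opening.

Fallback, setting out from 3 and coming back at 9: the acceptor and the activation mode are changed to iminium catalysis. Compound 3 is ozonised as in step 2 (via 5 and 6) but olefinated with 2-(triphenyl-λ5-phosphanylidene)propanal to give (2E,9E)-6-hydroxy-2,6,10-trimethylundeca-2,9-dienedial F1. Perhydrolysis as in step 3 gives (2E,9E)-6-hydroperoxy-2,6,10-trimethylundeca-2,9-dienedial F2. With 9-amino-9-deoxy-epi-quinine (20 mol%) and CF3CO2H in toluene at 0 °C, one enal arm is activated as its iminium ion, the hydroperoxide closes onto it and the enamine is protonated under catalyst control to give (2S)-2-[(3S,6S)-6-methyl-6-[(3E)-4-methyl-5-oxopent-3-en-1-yl]-1,2-dioxan-3-yl]propanal F3. Pinnick oxidation (NaClO2, NaH2PO4, 2-methylbut-2-ene) of both formyl groups gives (2S)-2-[(3S,6S)-6-[(3E)-4-carboxypent-3-en-1-yl]-6-methyl-1,2-dioxan-3-yl]propanoic acid F4, and trimethylsilyldiazomethane in MeOH/toluene gives 9.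

**Second: step 8.** The 2-lithioalkene 16 may attack the O–O bond or the ester of 11, or its basicity may open the ring by retro-Michael reaction.

Fallback, setting out from 11 and coming back at 18: the C9–C10 bond is made by acyl cross-coupling instead of carbonyl addition, which also makes the oxidation step unnecessary. Pinnick oxidation of 11 gives methyl (2S)-2-[(3S,6R)-6-(2-carboxyethyl)-6-methyl-1,2-dioxan-3-yl]propanoate F5. 1-Chloro-N,N,2-trimethylprop-1-en-1-amine in CH2Cl2 at 0 °C gives methyl (2S)-2-[(3S,6R)-6-(3-chloro-3-oxopropyl)-6-methyl-1,2-dioxan-3-yl]propanoate F6. Separately, 16 (made from 15 as in step 8) is quenched with Bu3SnCl to give 2-methyl-6-(tributylstannyl)hept-6-en-2-ol F7. Stille acylation of F6 with F7 (Pd2(dba)3, tri(2-furyl)phosphine, THF, 50 °C) gives 18 directly.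

**Third: step 3.** The tertiary cation can eliminate, and strong acid with concentrated H2O2 may attack the esters or trigger oxa-Michael closure of the tertiary alcohol.

Fallback, setting out from 7 and coming back at 8: the C6–O bond is made by radical hydrogen-atom transfer instead of through the cation. Dehydration of 7 with methyl N-(triethylammoniosulfonyl)carbamate (Burgess reagent, toluene, 50 °C) gives a mixture of dimethyl (2E,9E)-2,10-dimethyl-6-methylideneundeca-2,9-dienedioate F8 and dimethyl (2E,9E)-2,6,10-trimethylundeca-2,5,9-trienedioate F9. Both give the same tertiary C6 radical under Mukaiyama–Isayama conditions (Co(thd)2, that is bis(2,2,6,6-tetramethylheptane-3,5-dionato)cobalt, O2, Et3SiH, ClCH2CH2Cl, rt), which leave the electron-poor enoates alone, and so converge on dimethyl (2E,9E)-2,6,10-trimethyl-6-[(triethylsilyl)peroxy]undeca-2,9-dienedioate F10. HCl (cat.) in MeOH at 0 °C removes the silyl group to give 8.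

## Further compounds

F1 | step 4 | (2E,9E)-6-hydroxy-2,6,10-trimethylundeca-2,9-dienedial | O=C/C(C)=C/CCC(C)(O)CC/C=C(\C)C=O
F2 | step 4 | (2E,9E)-6-hydroperoxy-2,6,10-trimethylundeca-2,9-dienedial | O=C/C(C)=C/CCC(C)(OO)CC/C=C(\C)C=O
F3 | step 4 | (2S)-2-[(3S,6S)-6-methyl-6-[(3E)-4-methyl-5-oxopent-3-en-1-yl]-1,2-dioxan-3-yl]propanal | O=C/C(C)=C/CC[C@@]1(C)CC[C@@H]([C@H](C)C=O)OO1
F4 | step 4 | (2S)-2-[(3S,6S)-6-[(3E)-4-carboxypent-3-en-1-yl]-6-methyl-1,2-dioxan-3-yl]propanoic acid | OC(=O)/C(C)=C/CC[C@@]1(C)CC[C@@H]([C@H](C)C(=O)O)OO1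
F5 | step 8 | methyl (2S)-2-[(3S,6R)-6-(2-carboxyethyl)-6-methyl-1,2-dioxan-3-yl]propanoate | OC(=O)CC[C@@]1(C)CC[C@@H]([C@H](C)C(=O)OC)OO1
F6 | step 8 | methyl (2S)-2-[(3S,6R)-6-(3-chloro-3-oxopropyl)-6-methyl-1,2-dioxan-3-yl]propanoate | ClC(=O)CC[C@@]1(C)CC[C@@H]([C@H](C)C(=O)OC)OO1
F7 | step 8 | 2-methyl-6-(tributylstannyl)hept-6-en-2-ol | C=C(CCCC(C)(C)O)[Sn](CCCC)(CCCC)CCCC
F8 | step 3 | dimethyl (2E,9E)-2,10-dimethyl-6-methylideneundeca-2,9-dienedioate | COC(=O)/C(C)=C/CCC(=C)CC/C=C(\C)C(=O)OC
F9 | step 3 | dimethyl (2E,9E)-2,6,10-trimethylundeca-2,5,9-trienedioate (5E and 5Z) | COC(=O)/C(C)=C/CC=C(C)CC/C=C(\C)C(=O)OC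
F10 | step 3 | dimethyl (2E,9E)-2,6,10-trimethyl-6-[(triethylsilyl)peroxy]undeca-2,9-dienedioate | COC(=O)/C(C)=C/CCC(C)(OO[Si](CC)(CC)CC)CC/C=C(\C)C(=O)OC
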